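The vessel was closed, stirred and held at one temperature, and substrate met partner in it at several charges.

| flask | substrate | partner | remark | time |
|---|---|---|---|---|
| autumn | 5 mM | 0.12 mM | run made earlier |  |
| dusk | 5 mM | 6.9 mM | run made earlier |  |
| south-west | 5.0 mM | 0.0800 mM |  | 2.0 min |
| east | 5.0 mM | 0.200 mM |  | 2.0 min |
| south | 5.0 mM | 0.600 mM |  | 2.0 min |
| south-east | 5.0 mM | 2.00 mM |  | 2.0 min |
| west | 5.0 mM | 6.00 mM |  | 2.0 min |

- autumn (time / s: first product / %): 10.0: 3.7; 20.0: 0.4; 40.0: 2.3; 60.0: 0.6; 80.0: 1.6
- dusk (time / s: first product / %): 15.0: 13.6; 30.0: 10.7; 50.0: 11.7; 60.0: 8.9; 80.0: 8.5

(standard deviation of a reading: 1 percentage point)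

- the numbers in the tables scatter with a standard deviation of 1 percentage point
- steps under discussion: partner + first product -> over-reaction product; partner + first product -> bis adduct; substrate + partner -> first product; partner <-> dormant form; substrate + partner -> other mono adduct; partner + other mono adduct -> bis adduct
- "hardly changes" means that all values lie within two and a half points (for a concentration: within two and a half percent of the largest)

1. amount of first product at the end, in percent of the substrate charged for south-west, east, south, south-east, west, in this order
2. how that number moves from the first to the last of them (falls all the way / rises, then falls / hardly changes / falls, then rises / rises all the way)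

I ordered what I knew as a ladder of time scales. The first rung was partner's work in the autumn run. Its charge of 0.12 mM stood against 5 mM of substrate, so partner was the limiting reagent there. Those readings showed no trend I could hold against the scatter from 10.0 s on. I therefore took that work as over within the asked 2.0 min, which is longer than the autumn run's last reading at 80.0 s.

On the next rung stood the substrate, which I froze. The autumn partner charge was 2.40% of it, so I held substrate at its charge. Each partner then met the same odds, and first product should follow the partner charge in a straight line.

The autumn readings averaged 1.72%. That reading gave 0.717, which I named the capture share: first product formed per partner charged while substrate stays frozen. Multiplied by partner charge over substrate charge, it gave 1.15% for south-west.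

The last rung was the loss seen in the dusk run, where partner exceeded substrate. First product read 13.6% at 15.0 s and 8.5% at 80.0 s, so I took it that excess partner was spending first product there. The last three dusk readings averaged 9.70%, and I took that for west, whose charge lies near dusk's. For south-east the share gave 28.7%, above dusk's first reading. I distrusted the freeze there and expected a rise, then a fall.

The forecast, not identical with my figures, gave 1.1%, 2.7%, 7%, 13% and 10%, shape rises, then falls, with the words “yield ≈ 0.7 × partner/substrate at low loading”.

The flasks gave 1.25%, 2.92%, 7.07%, 13.2% and 10.0%, in the order asked. The shape was rises, then falls, and the row turned at 2.9 mM of partner.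

    partner + first product → over-reaction product (k = 0.980 M⁻¹ s⁻¹)
    partner + first product → bis adduct (k = 40.0 M⁻¹ s⁻¹)
    substrate + partner → first product (k = 9.20 M⁻¹ s⁻¹)
    partner ⇌ dormant form (K = 0.730, k = 0.0430 s⁻¹)
    substrate + partner → other mono adduct (k = 1.50 M⁻¹ s⁻¹)
    partner + other mono adduct → bis adduct (k = 8.00 M⁻¹ s⁻¹)

In south-west, the half-life of first product through over-reaction product alone, other concentrations as charged, was 150 min, long against 2.0 min, and that step changed nothing there. The capture share had given 1.15% for south-west, which stood at 1.25%. Carried to east, the share gave 2.87%. East stood at 2.92%, with 96.4% of its substrate left at 2.00 min.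

All runs were generated by integration with made-up constants, and the scatter is random.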